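The flavanone is cut at the C2–C3 bond of ring C. C2 carries one hydrogen, the ring oxygen O1 and the aryl carbon C1' of ring B, so it is drawn from the O-benzylic methylene of a ring B benzyl ether on ring A, and C3 from a diazomethyl ketone carbon. A chiral dirhodium carboxylate turns the diazoketone into a carbene that inserts into one of the two enantiotopic benzylic C–H bonds, closing ring C and setting the (2S) centre in one operation. The precursor is a 2-(arylmethoxy)-4,6-bis(triisopropylsilyloxy)phenyl diazomethyl ketone whose ring B already carries bromine, methoxy and prenyl; the diene arrives afterwards by cross-coupling.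

Key step: step 8

Assumption: one enantiomer of Rh2(PTTL)4, dirhodium tetrakis[N-phthaloyl-tert-leucinate], is taken to deliver the (2S) product; that enantiomer is chosen by trial.

Step 1
Reactants: 1 3,5-dibromo-4-hydroxybenzaldehyde
Product: 2 3,5-dibromo-4-methoxybenzaldehyde
Conditions: MeI, K2CO3, DMF, rt
Reagents that add atoms: iodomethane, CI
Why: Williamson O-methylation of an acidic, di-ortho-brominated phenol should proceed cleanly, the aldehyde being inert to carbonate.

Step 2
Reactants: 2 3,5-dibromo-4-methoxybenzaldehyde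
Product: 3 1,3-dibromo-5-(dimethoxymethyl)-2-methoxybenzene (the dimethyl acetal of 2)
Conditions: HC(OMe)3, TsOH·H2O (cat.), MeOH, rt
Reagents that add atoms: trimethyl orthoformate, COC(OC)OC; methanol, CO (solvent, exchanges with the orthoformate)
Why: Acid-catalysed acetalisation, driven by the orthoformate as water scavenger, should mask the aldehyde against the organolithium of the next step.

Step 3
Reactants: 3 1,3-dibromo-5-(dimethoxymethyl)-2-methoxybenzene; 4 prenyl bromide (1-bromo-3-methylbut-2-ene)
Product: 7 3-bromo-4-methoxy-5-(3-methylbut-2-enyl)benzaldehyde, via aryllithium 5 (not isolated), via prenylated dimethyl acetal 6 (not isolated)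
Conditions: n-BuLi (1.0 equiv), THF, −78 °C; then CuBr·SMe2 (10 mol%), 4, −78 → 0 °C; then 1 M HCl, THF, rt
Reagents that add atoms: water, O (aldehyde oxygen on acetal hydrolysis); n-butyllithium, [Li]CCCC (lithium of 5 only)
Why: Bromine–lithium exchange at one of two equivalent methoxy-flanked bromides should stop after the first exchange because the aryl anion deactivates the second, the copper-assisted alkylation at the primary carbon of the allylic bromide should give the linear prenyl arene, and dilute acid should unmask the aldehyde without touching the trisubstituted alkene.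

Step 4
Reactants: 7 3-bromo-4-methoxy-5-(3-methylbut-2-enyl)benzaldehyde
Product: 8 [3-bromo-4-methoxy-5-(3-methylbut-2-enyl)phenyl]methanol
Conditions: NaBH4, MeOH, 0 °C
Reagents that add atoms: none
Why: Borohydride reduction of an aryl aldehyde is chemoselective beside an aryl bromide and an isolated alkene.

Step 5
Reactants: 9 2,4,6-trihydroxyacetophenone
Product: 10 1-[2-hydroxy-4,6-bis(triisopropylsilyloxy)phenyl]ethanone
Conditions: i-Pr3SiCl (2.2 equiv), imidazole, DMF, 0 °C → rt
Reagents that add atoms: chlorotriisopropylsilane, CC(C)[Si](Cl)(C(C)C)C(C)C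
Why: Phenol silylation should stop at the bis-ether because the last ortho hydroxyl is hydrogen-bonded to the carbonyl and shielded from the bulky chlorosilane, and triisopropylsilyl is chosen over smaller silyl groups for its resistance to base, to silyl migration and to attack by a carbene.

Step 6
Reactants: 10 1-[2-hydroxy-4,6-bis(triisopropylsilyloxy)phenyl]ethanone; 8 [3-bromo-4-methoxy-5-(3-methylbut-2-enyl)phenyl]methanol
Product: 11 1-[2-{[3-bromo-4-methoxy-5-(3-methylbut-2-enyl)phenyl]methoxy}-4,6-bis(triisopropylsilyloxy)phenyl]ethanone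
Conditions: PPh3, DIAD, THF, 0 °C → rt
Reagents that add atoms: none
Why: Mitsunobu etherification of an acidic phenol with a primary benzylic alcohol runs under neutral conditions, which should leave untouched the aryl silyl ethers that a carbonate-mediated benzylation would put at risk.

Step 7
Reactants: 11 1-[2-{[3-bromo-4-methoxy-5-(3-methylbut-2-enyl)phenyl]methoxy}-4,6-bis(triisopropylsilyloxy)phenyl]ethanone
Product: 14 2-diazo-1-[2-{[3-bromo-4-methoxy-5-(3-methylbut-2-enyl)phenyl]methoxy}-4,6-bis(triisopropylsilyloxy)phenyl]ethanone, via lithium enolate 12 (not isolated), via trifluoroacetyl diketone 13 (not isolated)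
Conditions: LiN(SiMe3)2 (1.1 equiv), THF, −78 °C; CF3CO2CH2CF3, −78 °C; aqueous work-up; then MsN3, Et3N, H2O (1 equiv), MeCN, rt
Reagents that add atoms: methanesulfonyl azide, CS(=O)(=O)N=[N+]=[N-] (the two diazo nitrogens); 2,2,2-trifluoroethyl trifluoroacetate, O=C(OCC(F)(F)F)C(F)(F)F (trifluoroacetyl group of 13 only); lithium bis(trimethylsilyl)amide, [Li]N([Si](C)(C)C)[Si](C)(C)C (lithium of 12 only)
Why: In this detrifluoroacetylative diazo transfer, trifluoroacetylation of the kinetic enolate activates the methyl ketone so that the sulfonyl azide should transfer N2 to the α-carbon with loss of the trifluoroacetyl group as its N-sulfonyl amide, while the bulky silyl ethers resist transfer to the enolate oxygen at −78 °C.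

Step 8
Reactants: 14 2-diazo-1-[2-{[3-bromo-4-methoxy-5-(3-methylbut-2-enyl)phenyl]methoxy}-4,6-bis(triisopropylsilyloxy)phenyl]ethanone
Product: 15 (2S)-2-[3-bromo-4-methoxy-5-(3-methylbut-2-enyl)phenyl]-5,7-bis(triisopropylsilyloxy)chroman-4-one
Conditions: Rh2(PTTL)4 (1 mol%, enantiomer giving (2S)-15), CH2Cl2, 0 °C, 14 added over 3 h by syringe pump, final concentration 0.01 M
Reagents that add atoms: none
Why: Dinitrogen loss from 14 at the dimer of divalent rhodium gives an electrophilic acceptor carbene at the future C3, which inserts into one benzylic C–H bond of the ArCH2O group through a concerted, asynchronous three-centre transition state with hydride-like transfer, forming the C2–C3 bond. The closest known reaction type is the chiral dirhodium-carboxylate-catalysed intramolecular C–H insertion of 2-alkoxyaryl diazoketones to chroman-4-ones. Ring C closes as a six-membered ring by insertion at the sixth atom counted from the carbene carbon (1,6-insertion), since the fifth atom, which would give a five-membered ring, is the ether oxygen and carries no hydrogen. C2 is set under catalyst control: the pocket formed by the four N-phthaloyl-tert-leucinate ligands should allow only one of the two enantiotopic benzylic hydrogens, the one that keeps ring B away from the ligand wall, to reach the carbene carbon. The step needs chemoselectivity for C–H insertion over oxonium ylide formation at the benzylic ether oxygen with 1,2-benzyl shift to a benzofuranone, over attack on the silyl ether oxygen and over cyclopropanation of the prenyl alkene. This is secured by the double activation of the C–H bond by O1 and the 4-methoxyaryl ring, by the bulky triisopropylsilyl groups that shield the second ortho oxygen and offer no activated C–H bond within reach, and by slow addition at high dilution.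

Step 9
Reactants: 16 2-methylbut-1-en-3-yne
Product: 17 (E)-4,4,5,5-tetramethyl-2-(3-methylbuta-1,3-dienyl)-1,3,2-dioxaborolane
Conditions: pinacolborane, Cp2Zr(H)Cl (5 mol%), Et3N (10 mol%), CH2Cl2, rt, sealed vessel
Reagents that add atoms: pinacolborane, B1OC(C)(C)C(C)(C)O1
Why: Zirconocene-hydride-catalysed syn hydroboration of the terminal alkyne should place boron at the terminus with E geometry, the 1,1-disubstituted alkene being much less reactive toward hydrozirconation.

Step 10
Reactants: 15 (2S)-2-[3-bromo-4-methoxy-5-(3-methylbut-2-enyl)phenyl]-5,7-bis(triisopropylsilyloxy)chroman-4-one; 17 (E)-4,4,5,5-tetramethyl-2-(3-methylbuta-1,3-dienyl)-1,3,2-dioxaborolane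
Product: 18 (2S)-2-{4-methoxy-3-[(1E)-3-methylbuta-1,3-dienyl]-5-(3-methylbut-2-enyl)phenyl}-5,7-bis(triisopropylsilyloxy)chroman-4-one
Conditions: Pd(OAc)2 (5 mol%), SPhos (10 mol%), K3PO4 (2 equiv), THF/H2O (10:1), 40 °C
Reagents that add atoms: none
Why: Suzuki–Miyaura coupling of the aryl bromide with the (E)-alkenylboronate retains the alkene geometry, and the electron-rich biarylphosphine should allow a low temperature and a mild phosphate base so that enolisation at C3 and ring opening to the chalcone, which would erode C2, stay slow.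

Step 11
Reactants: 18 (2S)-2-{4-methoxy-3-[(1E)-3-methylbuta-1,3-dienyl]-5-(3-methylbut-2-enyl)phenyl}-5,7-bis(triisopropylsilyloxy)chroman-4-one
Product: 19 (2S)-5,7-dihydroxy-2-{4-methoxy-3-[(1E)-3-methylbuta-1,3-dienyl]-5-(3-methylbut-2-enyl)phenyl}chroman-4-one
Conditions: Bu4NF, AcOH (1:1, 2.5 equiv each), THF, 0 °C → rt
Reagents that add atoms: none
Why: Fluoride should cleave both aryl Si–O bonds, and the acetic acid buffer keeps the medium from becoming basic enough to open ring C by retro-oxa-Michael reaction, so the C2 configuration, the diene and the prenyl group are preserved.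

Compound list

1 | 3,5-dibromo-4-hydroxybenzaldehyde | O=Cc1cc(Br)c(O)c(Br)c1 | starting material
2 | 3,5-dibromo-4-methoxybenzaldehyde | COc1c(Br)cc(C=O)cc1Br | intermediate
3 | 1,3-dibromo-5-(dimethoxymethyl)-2-methoxybenzene | COc1c(Br)cc(C(OC)OC)cc1Br | intermediate
4 | prenyl bromide (1-bromo-3-methylbut-2-ene) | CC(C)=CCBr | starting material
5 | [3-bromo-5-(dimethoxymethyl)-2-methoxyphenyl]lithium (formed in the flask) | [Li]c1cc(C(OC)OC)cc(Br)c1OC | intermediate
6 | 1-bromo-5-(dimethoxymethyl)-2-methoxy-3-(3-methylbut-2-enyl)benzene (formed in the flask) | COC(OC)c1cc(Br)c(OC)c(CC=C(C)C)c1 | intermediate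
7 | 3-bromo-4-methoxy-5-(3-methylbut-2-enyl)benzaldehyde | O=Cc1cc(Br)c(OC)c(CC=C(C)C)c1 | intermediate
8 | [3-bromo-4-methoxy-5-(3-methylbut-2-enyl)phenyl]methanol | OCc1cc(Br)c(OC)c(CC=C(C)C)c1 | intermediate
9 | 2,4,6-trihydroxyacetophenone | CC(=O)c1c(O)cc(O)cc1O | starting material
10 | 1-[2-hydroxy-4,6-bis(triisopropylsilyloxy)phenyl]ethanone | CC(=O)c1c(O)cc(O[Si](C(C)C)(C(C)C)C(C)C)cc1O[Si](C(C)C)(C(C)C)C(C)C | intermediate
11 | 1-[2-{[3-bromo-4-methoxy-5-(3-methylbut-2-enyl)phenyl]methoxy}-4,6-bis(triisopropylsilyloxy)phenyl]ethanone | CC(=O)c1c(O[Si](C(C)C)(C(C)C)C(C)C)cc(O[Si](C(C)C)(C(C)C)C(C)C)cc1OCc1cc(Br)c(OC)c(CC=C(C)C)c1 | intermediate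
12 | lithium enolate of 11 (formed in the flask) | C=C(O[Li])c1c(O[Si](C(C)C)(C(C)C)C(C)C)cc(O[Si](C(C)C)(C(C)C)C(C)C)cc1OCc1cc(Br)c(OC)c(CC=C(C)C)c1 | intermediate
13 | 1-[2-{[3-bromo-4-methoxy-5-(3-methylbut-2-enyl)phenyl]methoxy}-4,6-bis(triisopropylsilyloxy)phenyl]-4,4,4-trifluorobutane-1,3-dione (carried on crude) | O=C(CC(=O)C(F)(F)F)c1c(O[Si](C(C)C)(C(C)C)C(C)C)cc(O[Si](C(C)C)(C(C)C)C(C)C)cc1OCc1cc(Br)c(OC)c(CC=C(C)C)c1 | intermediate
14 | 2-diazo-1-[2-{[3-bromo-4-methoxy-5-(3-methylbut-2-enyl)phenyl]methoxy}-4,6-bis(triisopropylsilyloxy)phenyl]ethanone | [N-]=[N+]=CC(=O)c1c(O[Si](C(C)C)(C(C)C)C(C)C)cc(O[Si](C(C)C)(C(C)C)C(C)C)cc1OCc1cc(Br)c(OC)c(CC=C(C)C)c1 | intermediate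
15 | (2S)-2-[3-bromo-4-methoxy-5-(3-methylbut-2-enyl)phenyl]-5,7-bis(triisopropylsilyloxy)chroman-4-one | Brc1cc([C@@H]2CC(=O)c3c(O[Si](C(C)C)(C(C)C)C(C)C)cc(O[Si](C(C)C)(C(C)C)C(C)C)cc3O2)cc(CC=C(C)C)c1OC | intermediate
16 | 2-methylbut-1-en-3-yne | C=C(C)C#C | starting material
17 | (E)-4,4,5,5-tetramethyl-2-(3-methylbuta-1,3-dienyl)-1,3,2-dioxaborolane | C=C(C)/C=C/B1OC(C)(C)C(C)(C)O1 | intermediate
18 | (2S)-2-{4-methoxy-3-[(1E)-3-methylbuta-1,3-dienyl]-5-(3-methylbut-2-enyl)phenyl}-5,7-bis(triisopropylsilyloxy)chroman-4-one | C=C(C)/C=C/c1cc([C@@H]2CC(=O)c3c(O[Si](C(C)C)(C(C)C)C(C)C)cc(O[Si](C(C)C)(C(C)C)C(C)C)cc3O2)cc(CC=C(C)C)c1OC | intermediate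
19 | (2S)-5,7-dihydroxy-2-{4-methoxy-3-[(1E)-3-methylbuta-1,3-dienyl]-5-(3-methylbut-2-enyl)phenyl}chroman-4-one | C=C(C)/C=C/c1cc([C@@H]2CC(=O)c3c(O)cc(O)cc3O2)cc(CC=C(C)C)c1OC | target

Total step count: 11. Longest linear sequence: 9 steps (steps 1, 2, 3, 4, 6, 7, 8, 10 and 11, from 1 to 19); steps 5 and 9 are one-step side branches.

Steps most likely to fail

Step 8. The carbene may be captured by the benzylic ether oxygen, giving an oxonium ylide and a 1,2-benzyl shift, or the acceptor-only carbene may discriminate poorly between the two enantiotopic hydrogens. The fallback sets out from 10 and 7 and comes back at 15. Pyrrolidine-mediated condensation of 10 with 7 (pyrrolidine, MeCN, 50 °C; enamine aldol, dehydration and oxa-Michael closure of the chalcone) should give racemic 2-[3-bromo-4-methoxy-5-(3-methylbut-2-enyl)phenyl]-5,7-bis(triisopropylsilyloxy)chroman-4-one F1. Kinetic resolution by asymmetric transfer hydrogenation follows, with RuCl(p-cymene)(TsDPEN) and HCO2H/Et3N, using the ligand antipode that reduces the (2R)-ketone faster and stopping near half conversion. It should convert the unwanted enantiomer into (2R,4R)-2-[3-bromo-4-methoxy-5-(3-methylbut-2-enyl)phenyl]-5,7-bis(triisopropylsilyloxy)chroman-4-ol F2, which is removed by chromatography, leaving (2S)-ketone 15. Both operations are known for flavanones; the cost is that at most half of the material is carried forward.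

Step 10. Enolisation at C3 under the phosphate base, followed by reversible opening of ring C to the chalcone, may erode the C2 configuration, and the aryl silyl ethers may be partly lost (the latter converges in step 11). The fallback sets out from 15 and 16 and comes back at 18. Radical hydrostannation of 16 (Bu3SnH, AIBN cat., 80 °C, equilibrated to the E isomer) should give (E)-tributyl(3-methylbuta-1,3-dienyl)stannane F3. A base-free Stille coupling with 15 (Pd(PPh3)4, toluene, 90 °C) then forms the same aryl–alkenyl bond under neutral conditions and gives 18.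

Step 7. Silyl transfer from the ortho phenolic oxygen to the enolate oxygen, or incomplete C-acylation of the hindered enolate, may divert the methyl ketone before diazo transfer. The fallback sets out from 11 and comes back at 14. Condensation of 11 with N,N-dimethylformamide dimethyl acetal (toluene, 100 °C) should give the enaminone (E)-1-[2-{[3-bromo-4-methoxy-5-(3-methylbut-2-enyl)phenyl]methoxy}-4,6-bis(triisopropylsilyloxy)phenyl]-3-(dimethylamino)prop-2-en-1-one F4. Treatment with tosyl azide (MeCN, rt) then effects a base-free diazo transfer by cycloaddition of the azide to the enamine and fragmentation, giving diazoketone 14 and the N-sulfonyl formamidine; no metal enolate is formed at any stage.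

Further compounds

F1 | step 8 | racemic 2-[3-bromo-4-methoxy-5-(3-methylbut-2-enyl)phenyl]-5,7-bis(triisopropylsilyloxy)chroman-4-one | Brc1cc(C2CC(=O)c3c(O[Si](C(C)C)(C(C)C)C(C)C)cc(O[Si](C(C)C)(C(C)C)C(C)C)cc3O2)cc(CC=C(C)C)c1OC
F2 | step 8 | (2R,4R)-2-[3-bromo-4-methoxy-5-(3-methylbut-2-enyl)phenyl]-5,7-bis(triisopropylsilyloxy)chroman-4-ol | COc1c(Br)cc([C@H]2C[C@@H](O)c3c(O[Si](C(C)C)(C(C)C)C(C)C)cc(O[Si](C(C)C)(C(C)C)C(C)C)cc3O2)cc1CC=C(C)C
F3 | step 10 | (E)-tributyl(3-methylbuta-1,3-dienyl)stannane | C=C(C)/C=C/[Sn](CCCC)(CCCC)CCCC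
F4 | step 7 | (E)-1-[2-{[3-bromo-4-methoxy-5-(3-methylbut-2-enyl)phenyl]methoxy}-4,6-bis(triisopropylsilyloxy)phenyl]-3-(dimethylamino)prop-2-en-1-one | CN(C)/C=C/C(=O)c1c(O[Si](C(C)C)(C(C)C)C(C)C)cc(O[Si](C(C)C)(C(C)C)C(C)C)cc1OCc1cc(Br)c(OC)c(CC=C(C)C)c1
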